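All runs were computed on assumed constants, and the scatter is random.

A single stopped run cannot say whether it stopped at a fixed amount of target or at a fixed proportion to what is dissolved, and cedar is the run that stopped: target 59.3% at 4.00 min, 57.2% at 8.00 min. Elm, the flask asked about, has twice the charge and is still climbing.

| flask | solid substrate | gas | remark | time |
|---|---|---|---|---|
| elm | 0.20 M | 18 mM (held) | the very flask that is asked about, followed so far |  |
| cedar | 0.10 M | 18 mM (held) | run made earlier |  |
| flask | 0.20 M | 18 mM (held) |  | 10 min |

elm run (percent of the solid substrate charged)

| time / s | target / % | dissolved substrate / % |
|---|---|---|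
| 10.0 | 0 | 5.4 |
| 30.0 | 5.4 | 8.8 |
| 60.0 | 11.6 | 13.7 |
| 80.0 | 15.2 | 13.4 |
| 120 | 20.3 | 16.8 |

cedar run (percent of the solid substrate charged)

| time / min | target / % | dissolved substrate / % |
|---|---|---|
| 0.500 | 9.1 | 20.6 |
| 1.00 | 22.0 | 27.0 |
| 2.00 | 46.6 | 35.7 |
| 4.00 | 59.3 | 26.2 |
| 8.00 | 57.2 | 24.6 |

(readings scatter by 1 percentage point)

- as a solid, counted per litre of solution: solid substrate
- the numbers in the tables scatter by 1 percentage point (one standard deviation)
- at the start none of the gas is in solution
- at the start none of the solid substrate is in solution
- dissolved substrate means what is dissolved; the solid is not counted in it

- target at 10 min, in percent of the solid substrate charged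
- concentration of dissolved substrate in solution at 5.0 min, in percent of saturation
- the change that raises the amount of target at 10 min, in percent of the solid substrate charged most ("none" if none brings more than 2 percentage points) (violet / amber / green / grey / none)
- amount of target at 10 min, in percent of the solid substrate charged, after green

- violet: doubling the solubility of the solid substrate, all else as stated
- amber: doubling the dissolution coefficient of the solid substrate, all else as stated
- green: doubling the transfer coefficient of the gas, all else as stated
- grey: doubling the saturation concentration of gas, all else as stated

Two chemists read these runs differently. The first sees about the same c(target) at about the same time, 46.6 mM in cedar at 2.00 min and 40.6 mM in elm at 120 s, and takes cedar's stop as a fixed amount. Hence the forecast: “Elm should therefore also stall”, giving 28%, saturation 95%, best change green, and 41% after green.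

The second holds that cedar stopped at a balance under held gas (thermodynamic control), which follows proportions and not amounts. From cedar's last two readings she keeps 2.29 as the stop ratio, c(target) over c(dissolved substrate) once a flask at this gas level stands still. Cedar's last reading leaves 18.2% of the charge unaccounted for. Keeping that share and taking the whole charge as dissolved, she reckons 57.0% for elm, against the forecast's 28%. At elm's rate so far, 20.3 mM/min, that takes 5.61 min, shorter than 10 min. Her view ties the ratio to the gas level and not to the speed of transfer, so she picks grey and leaves green at 57.0%.

The simulation gives 56.2%.

    gas ⇌ partner, rate k1*(csat - [partner]) (kL = 0.230 /s)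
    target ⇌ isomer of the product (K = 0.370, k = 0.00280 /s)
    dissolved substrate + partner ⇌ target (K = 130 /M, k = 2.00 /M/s)
    solid substrate ⇌ dissolved substrate, rate k4*(cs4 - [dissolved substrate]) while solid is left; crystals form when [dissolved substrate] > cs4 (solubility = 0.0690 M, k = 0.0170 /s)

Dissolved substrate at 5.0 min stands at 72.8% of saturation, grey adds 7.2 percentage points, and green gives 56.1%. This flask, read at 2.5 min, holds 28.6% target, about the forecast's figure. At 10 min the ratio in this flask is 2.33, beside the 2.29 read from cedar. The neighbour charged with 0.34 M has a ratio of 2.14 at 10 min, lower than the value read from cedar, and its solid substrate stands at 31.9% of its charge.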